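Ring A is built, not decorated. It is cut at C1–C2, C2–C3, C4–C5 and C5–C6 into a chiral dienyl diazo ketone (C2–C5 with the C3 side chain and its stereocentre) and an aryl alkynyl ether that already carries ring B on the C6 oxygen and a protected hydroxymethyl on C1. One photochemical–thermal cascade (Wolff shift, ketene–alkyne cycloaddition, electrocyclic opening and closure) then assembles the whole ring regiospecifically. It exploits the pattern of ring A: oxygens at C2 and C6 meta to each other with the carbon substituent at C1 between them, the side chain at C3 and unsubstituted C4 and C5. The crowded diaryl ether is never made by coupling.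

Key step: step 14

Assumption: commercial (S)-3-hydroxy-γ-butyrolactone supplies the single stereocentre; its carbinol carbon becomes the benzylic carbinol of the target with unchanged spatial arrangement, and the descriptor is S at every stage.

Abbreviations: TES = triethylsilyl; TBS = tert-butyldimethylsilyl; SEM = 2-(trimethylsilyl)ethoxymethyl; PMB = 4-methoxybenzyl; ArB = 2-(TBSOCH2)-4-methyl-6-(SEMO)phenyl (ring B, numbered from its oxygen-bearing carbon).

**Route**

Step 1
Reactants: 1 (S)-3-hydroxy-γ-butyrolactone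
Product: 2 (S)-4-methylpentane-1,2,4-triol
Conditions: MeMgBr (4 equiv), THF, 0 °C → rt; sat. aq NH4Cl
Reagents that add atoms: methylmagnesium bromide, C[Mg]Br
Why: Double Grignard addition to the lactone carbonyl (the carbinol sits as its magnesium alkoxide) opens the ring to the gem-dimethyl carbinol without touching the stereocentre.

Step 2
Reactants: 2 (S)-4-methylpentane-1,2,4-triol
Product: 3 (S)-4-methyl-1,2,4-tris(triethylsilyloxy)pentane
Conditions: Et3SiOTf (3.6 equiv), 2,6-lutidine, CH2Cl2, −78 → 0 °C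
Reagents that add atoms: triethylsilyl trifluoromethanesulfonate, CC[Si](CC)(CC)OS(=O)(=O)C(F)(F)F
Why: Silyl triflate/lutidine silylation is strong enough for the tertiary hydroxyl, so all three oxygens are capped in one operation.

Step 3
Reactants: 3 (S)-4-methyl-1,2,4-tris(triethylsilyloxy)pentane
Product: 4 (S)-4-methyl-2,4-bis(triethylsilyloxy)pentanal
Conditions: (COCl)2, DMSO, CH2Cl2, −78 → −35 °C; Et3N, −78 → 0 °C
Reagents that add atoms: none
Why: Direct Swern oxidation of a primary triethylsilyl ether, in which only the unhindered primary ether is activated by chlorodimethylsulfonium chloride and desilylated in situ while the secondary and tertiary ethers remain; cold amine addition avoids epimerisation of the α-silyloxy aldehyde.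

Step 4
Reactants: 4 (S)-4-methyl-2,4-bis(triethylsilyloxy)pentanal; 5 1-(triphenylphosphoranylidene)propan-2-one
Product: 6 (S,E)-7-methyl-5,7-bis(triethylsilyloxy)oct-3-en-2-one
Conditions: toluene, 60 °C
Reagents that add atoms: none
Why: Wittig olefination with a ketone-stabilised ylide under neutral conditions gives the (E)-enone without epimerising the adjacent carbinol carbon.

Step 5
Reactants: 6 (S,E)-7-methyl-5,7-bis(triethylsilyloxy)oct-3-en-2-one
Product: 8 (S,E)-1-diazo-7-methyl-5,7-bis(triethylsilyloxy)oct-3-en-2-one, via trifluoroacetyl diketone 7 (not isolated)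
Conditions: LiN(SiMe3)2, THF, −78 °C; CF3CO2CH2CF3; aq NH4Cl; then MsN3, Et3N, H2O, MeCN, rt
Reagents that add atoms: methanesulfonyl azide, CS(=O)(=O)N=[N+]=[N-]; 2,2,2-trifluoroethyl trifluoroacetate, O=C(OCC(F)(F)F)C(F)(F)F (its atoms remain only in 7)
Why: Detrifluoroacetylative diazo transfer, that is kinetic enolisation at the methyl group, Claisen trifluoroacetylation to activate that carbon, then Regitz-type transfer from the sulfonyl azide with loss of the trifluoroacetyl group as its sulfonamide.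

Step 6
Reactants: 9 2-methoxy-4-methylphenol (creosol)
Product: 10 2-hydroxy-3-methoxy-5-methylbenzaldehyde
Conditions: MgCl2, Et3N, (CH2O)n, MeCN, reflux; 1 M HCl
Reagents that add atoms: paraformaldehyde (formaldehyde), C=O
Why: Magnesium-mediated ortho-formylation (Casnati–Skattebøl), in which the magnesium phenoxide delivers formaldehyde to the only free ortho position and a second formaldehyde oxidises the benzylic alkoxide to the aldehyde.

Step 7
Reactants: 10 2-hydroxy-3-methoxy-5-methylbenzaldehyde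
Product: 11 2,3-dihydroxy-5-methylbenzaldehyde
Conditions: BBr3, CH2Cl2, −78 °C → rt; H2O
Reagents that add atoms: none
Why: Lewis-acid cleavage of the aryl methyl ether with BBr3, which an aryl aldehyde tolerates.

Step 8
Reactants: 11 2,3-dihydroxy-5-methylbenzaldehyde
Product: 12 2-hydroxy-5-methyl-3-(SEM-oxy)benzaldehyde
Conditions: NaH (2.1 equiv), DMSO/THF, rt; SEMCl (1.0 equiv); aq NH4Cl
Reagents that add atoms: 2-(trimethylsilyl)ethoxymethyl chloride, C[Si](C)(C)CCOCCl
Why: Regioselective monoalkylation of the catecholate dianion, in which the 2-oxide is a sodium-chelated vinylogous carboxylate and the non-conjugated 3-oxide is therefore the nucleophile toward one equivalent of the chloromethyl ether.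

Step 9
Reactants: 12 2-hydroxy-5-methyl-3-(SEM-oxy)benzaldehyde
Product: 13 2-(hydroxymethyl)-4-methyl-6-(SEM-oxy)phenol
Conditions: NaBH4, MeOH, 0 °C
Reagents that add atoms: none
Why: Borohydride reduction of the aldehyde, to which the acetal and the phenol are inert.

Step 10
Reactants: 13 2-(hydroxymethyl)-4-methyl-6-(SEM-oxy)phenol
Product: 14 2-(TBS-oxymethyl)-4-methyl-6-(SEM-oxy)phenol (ArB–OH)
Conditions: TBSCl (1.05 equiv), imidazole, CH2Cl2, 0 °C
Reagents that add atoms: tert-butyldimethylsilyl chloride, CC(C)(C)[Si](C)(C)Cl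
Why: Chemoselective silylation, since under imidazole catalysis the primary alcohol reacts much faster than the doubly ortho-substituted phenol.

Step 11
Reactants: 14 ArB–OH; 15 trichloroethylene
Product: 17 ArB (E)-1,2-dichlorovinyl ether, via dichloroacetylene 16 (not isolated)
Conditions: K2CO3, DMF, 70 °C
Reagents that add atoms: none
Why: Base-induced elimination turns trichloroethylene into dichloroacetylene (generated and consumed in solution), to which the phenoxide adds in anti fashion to give the (E)-dichlorovinyl ether, the standard ynol ether precursor.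

Step 12
Reactants: 17 ArB (E)-1,2-dichlorovinyl ether
Product: 20 3-(ArB-oxy)prop-2-yn-1-ol, via chloroalkynyl ether 18 (not isolated), via lithium acetylide 19 (not isolated)
Conditions: n-BuLi (2.2 equiv), THF, −78 °C; (CH2O)n, −78 °C → rt; aq NH4Cl
Reagents that add atoms: paraformaldehyde (formaldehyde), C=O
Why: Deprotonation with β-elimination gives the chloroalkyne, chlorine–lithium exchange gives the lithium aryloxyacetylide, and this adds to formaldehyde, all faster at −78 °C than ortho-lithiation next to the acetal.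

Step 13
Reactants: 20 3-(ArB-oxy)prop-2-yn-1-ol
Product: 21 ArB 3-(PMB-oxy)prop-1-ynyl ether
Conditions: NaH, PMBCl, Bu4NI (cat.), THF/DMF, 0 °C → rt
Reagents that add atoms: 4-methoxybenzyl chloride, COc1ccc(CCl)cc1
Why: Williamson etherification of the propargylic alkoxide, whose basic conditions leave the acid-sensitive ynol ether alone.

Step 14
Reactants: 8 (S,E)-1-diazo-7-methyl-5,7-bis(triethylsilyloxy)oct-3-en-2-one (1.3 equiv); 21 ArB 3-(PMB-oxy)prop-1-ynyl ether
Product: 26 3-(ArB-oxy)-2-[(PMB-oxy)methyl]-6-[(S)-3-methyl-1,3-bis(TES-oxy)butyl]phenol, via vinylketene 22 (not isolated), via vinylcyclobutenone 23 (not isolated), via dienylketene 24 (not isolated), via cyclohexadienone 25 (not isolated)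
Conditions: hν (medium-pressure Hg lamp, Pyrex filter, >300 nm), ClCH2CH2Cl, 20 °C; then 80 °C
Reagents that add atoms: none
Why: Light expels N2 from 8 and the alkenyl group shifts to the former diazo carbon (Wolff rearrangement, forming C4–C5) to give vinylketene 22, whose carbonyl carbon is attacked by the electron-rich β-carbon of ynol ether 21, the dipole collapsing to the four-membered ring of 23 ([2+2] cycloaddition, forming C1–C2 and C5–C6). Reversible four-electron electrocyclic opening of 23 gives dienylketene 24, which closes ring A by a thermal six-electron disrotatory electrocyclisation (forming C2–C3), and enolisation of dienone 25 gives phenol 26. The closest known reaction is the Danheiser benzannulation in its diazo ketone (photo-Wolff) form with alkoxy- and siloxyalkynes, and aryloxyalkynes belong to the same class of ketenophilic ynol ethers. No stereocentre is created in the product, because the sp3 ring carbons of 23 and 25 vanish on aromatisation, and the silyl-protected carbinol, trans to the ketene across the (E)-alkene and without an acidic neighbour, is carried through unchanged. The only selectivity needed is regiochemical and is fixed by the polarisation of the alkyne by its oxygen, which places the aryloxy carbon meta to the new hydroxyl with the CH2OPMB carbon between them. Light above 300 nm excites the diazo ketone but not the arene chromophores, and the excess of 8 offsets ketene dimerisation.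

Step 15
Reactants: 26 ring A phenol
Product: 27 1-(ArB-oxy)-3-methoxy-2-[(PMB-oxy)methyl]-4-[(S)-3-methyl-1,3-bis(TES-oxy)butyl]benzene
Conditions: MeI, Cs2CO3, DMF, rt
Reagents that add atoms: iodomethane, CI
Why: Williamson O-methylation, for which caesium phenoxide in DMF copes with the two ortho substituents and silyl migration from an alkyl oxygen to the phenoxide is thermodynamically uphill.

Step 16
Reactants: 27 ring A methyl ether with CH2OPMB
Product: 28 {6-(ArB-oxy)-2-methoxy-3-[(S)-3-methyl-1,3-bis(TES-oxy)butyl]phenyl}methanol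
Conditions: DDQ (1.3 equiv), CH2Cl2/pH 7 phosphate buffer, 0 °C
Reagents that add atoms: none
Why: Oxidative cleavage of the p-methoxybenzyl ether by hydride abstraction with DDQ under cold buffered conditions that spare silyl ethers and the acetal; abstraction at the ring A methylene instead would lead to aldehyde 29, so both modes converge in step 17.

Step 17
Reactants: 28 ring A benzylic alcohol
Product: 29 6-(ArB-oxy)-2-methoxy-3-[(S)-3-methyl-1,3-bis(TES-oxy)butyl]benzaldehyde
Conditions: Dess–Martin periodinane, pyridine, CH2Cl2, 0 °C → rt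
Reagents that add atoms: none
Why: Dess–Martin oxidation of the hindered primary benzylic alcohol under buffered, essentially neutral conditions.

Step 18
Reactants: 29 ring A aldehyde
Product: 30 6-(ArB-oxy)-2-methoxy-3-[(S)-3-methyl-1,3-bis(TES-oxy)butyl]benzoic acid
Conditions: NaClO2, NaH2PO4, 2-methylbut-2-ene, t-BuOH/H2O, rt
Reagents that add atoms: sodium chlorite, [Na+].[O-]Cl=O
Why: Pinnick oxidation with an alkene scavenger for hypochlorous acid converts even a 2,6-disubstituted benzaldehyde into the acid without chlorinating the electron-rich rings.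

Step 19
Reactants: 30 protected acid
Product: 31 3-[(S)-1,3-dihydroxy-3-methylbutyl]-6-[2-hydroxy-6-(hydroxymethyl)-4-methylphenoxy]-2-methoxybenzoic acid (CNP0452050.2)
Conditions: Bu4NF (excess), THF, rt → 60 °C; then cold 0.5 M HCl to pH 3
Reagents that add atoms: none
Why: Fluoride cleaves the three silyl ethers and, on warming, the phenolic SEM acetal by β-silyl fragmentation, and the basic medium avoids ionisation of the electron-rich benzylic carbinol, so the S centre is retained.

**Compound list**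

1 | (S)-3-hydroxy-γ-butyrolactone | O=C1C[C@H](O)CO1 | starting material
2 | (S)-4-methylpentane-1,2,4-triol | OC[C@@H](O)CC(C)(C)O | intermediate
3 | (S)-4-methyl-1,2,4-tris(triethylsilyloxy)pentane | CC[Si](CC)(CC)OC[C@@H](O[Si](CC)(CC)CC)CC(C)(C)O[Si](CC)(CC)CC | intermediate
4 | (S)-4-methyl-2,4-bis(triethylsilyloxy)pentanal | O=C[C@@H](O[Si](CC)(CC)CC)CC(C)(C)O[Si](CC)(CC)CC | intermediate
5 | 1-(triphenylphosphoranylidene)propan-2-one | CC(=O)C=P(c1ccccc1)(c1ccccc1)c1ccccc1 | starting material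
6 | (S,E)-7-methyl-5,7-bis(triethylsilyloxy)oct-3-en-2-one | CC(=O)/C=C/[C@@H](O[Si](CC)(CC)CC)CC(C)(C)O[Si](CC)(CC)CC | intermediate
7 | (S,E)-1,1,1-trifluoro-9-methyl-7,9-bis(triethylsilyloxy)dec-5-ene-2,4-dione | O=C(CC(=O)/C=C/[C@@H](O[Si](CC)(CC)CC)CC(C)(C)O[Si](CC)(CC)CC)C(F)(F)F | intermediate (not isolated)
8 | (S,E)-1-diazo-7-methyl-5,7-bis(triethylsilyloxy)oct-3-en-2-one | [N-]=[N+]=CC(=O)/C=C/[C@@H](O[Si](CC)(CC)CC)CC(C)(C)O[Si](CC)(CC)CC | intermediate
9 | 2-methoxy-4-methylphenol (creosol) | COc1cc(C)ccc1O | starting material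
10 | 2-hydroxy-3-methoxy-5-methylbenzaldehyde | COc1cc(C)cc(C=O)c1O | intermediate
11 | 2,3-dihydroxy-5-methylbenzaldehyde | O=Cc1cc(C)cc(O)c1O | intermediate
12 | 2-hydroxy-5-methyl-3-{[2-(trimethylsilyl)ethoxy]methoxy}benzaldehyde | O=Cc1cc(C)cc(OCOCC[Si](C)(C)C)c1O | intermediate
13 | 2-(hydroxymethyl)-4-methyl-6-{[2-(trimethylsilyl)ethoxy]methoxy}phenol | OCc1cc(C)cc(OCOCC[Si](C)(C)C)c1O | intermediate
14 | 2-{[(tert-butyldimethylsilyl)oxy]methyl}-4-methyl-6-{[2-(trimethylsilyl)ethoxy]methoxy}phenol (ArB–OH) | CC(C)(C)[Si](C)(C)OCc1cc(C)cc(OCOCC[Si](C)(C)C)c1O | intermediate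
15 | trichloroethylene | ClC=C(Cl)Cl | starting material
16 | dichloroacetylene | ClC#CCl | intermediate (not isolated)
17 | ArB (E)-1,2-dichlorovinyl ether | Cl/C=C(Cl)\Oc1c(OCOCC[Si](C)(C)C)cc(C)cc1CO[Si](C)(C)C(C)(C)C | intermediate
18 | ArB chloroethynyl ether | ClC#COc1c(OCOCC[Si](C)(C)C)cc(C)cc1CO[Si](C)(C)C(C)(C)C | intermediate (not isolated)
19 | lithium (ArB-oxy)acetylide | [Li]C#COc1c(OCOCC[Si](C)(C)C)cc(C)cc1CO[Si](C)(C)C(C)(C)C | intermediate (not isolated)
20 | 3-(ArB-oxy)prop-2-yn-1-ol | OCC#COc1c(OCOCC[Si](C)(C)C)cc(C)cc1CO[Si](C)(C)C(C)(C)C | intermediate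
21 | ArB 3-(4-methoxybenzyloxy)prop-1-ynyl ether | COc1ccc(COCC#COc2c(OCOCC[Si](C)(C)C)cc(C)cc2CO[Si](C)(C)C(C)(C)C)cc1 | intermediate
22 | (S,E)-7-methyl-5,7-bis(triethylsilyloxy)octa-1,3-dien-1-one (vinylketene) | O=C=C/C=C/[C@@H](O[Si](CC)(CC)CC)CC(C)(C)O[Si](CC)(CC)CC | intermediate (not isolated)
23 | 3-(ArB-oxy)-2-[(PMB-oxy)methyl]-4-[(S,E)-5-methyl-3,5-bis(TES-oxy)hex-1-enyl]cyclobut-2-en-1-one | COc1ccc(COCC2=C(Oc3c(OCOCC[Si](C)(C)C)cc(C)cc3CO[Si](C)(C)C(C)(C)C)C(/C=C/[C@@H](O[Si](CC)(CC)CC)CC(C)(C)O[Si](CC)(CC)CC)C2=O)cc1 | intermediate (not isolated)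
24 | (3E,5E,7S)-3-(ArB-oxy)-9-methyl-2-[(PMB-oxy)methyl]-7,9-bis(TES-oxy)deca-1,3,5-trien-1-one (dienylketene) | COc1ccc(COCC(=C=O)/C(Oc2c(OCOCC[Si](C)(C)C)cc(C)cc2CO[Si](C)(C)C(C)(C)C)=C\C=C\[C@@H](O[Si](CC)(CC)CC)CC(C)(C)O[Si](CC)(CC)CC)cc1 | intermediate (not isolated)
25 | 3-(ArB-oxy)-2-[(PMB-oxy)methyl]-6-[(S)-3-methyl-1,3-bis(TES-oxy)butyl]cyclohexa-2,4-dien-1-one | COc1ccc(COCC2=C(Oc3c(OCOCC[Si](C)(C)C)cc(C)cc3CO[Si](C)(C)C(C)(C)C)C=CC([C@@H](O[Si](CC)(CC)CC)CC(C)(C)O[Si](CC)(CC)CC)C2=O)cc1 | intermediate (not isolated)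
26 | 3-(ArB-oxy)-2-[(PMB-oxy)methyl]-6-[(S)-3-methyl-1,3-bis(TES-oxy)butyl]phenol | Oc1c([C@@H](O[Si](CC)(CC)CC)CC(C)(C)O[Si](CC)(CC)CC)ccc(Oc2c(OCOCC[Si](C)(C)C)cc(C)cc2CO[Si](C)(C)C(C)(C)C)c1COCc1ccc(OC)cc1 | intermediate
27 | 1-(ArB-oxy)-3-methoxy-2-[(PMB-oxy)methyl]-4-[(S)-3-methyl-1,3-bis(TES-oxy)butyl]benzene | COc1c([C@@H](O[Si](CC)(CC)CC)CC(C)(C)O[Si](CC)(CC)CC)ccc(Oc2c(OCOCC[Si](C)(C)C)cc(C)cc2CO[Si](C)(C)C(C)(C)C)c1COCc1ccc(OC)cc1 | intermediate
28 | {6-(ArB-oxy)-2-methoxy-3-[(S)-3-methyl-1,3-bis(TES-oxy)butyl]phenyl}methanol | COc1c([C@@H](O[Si](CC)(CC)CC)CC(C)(C)O[Si](CC)(CC)CC)ccc(Oc2c(OCOCC[Si](C)(C)C)cc(C)cc2CO[Si](C)(C)C(C)(C)C)c1CO | intermediate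
29 | 6-(ArB-oxy)-2-methoxy-3-[(S)-3-methyl-1,3-bis(TES-oxy)butyl]benzaldehyde | COc1c([C@@H](O[Si](CC)(CC)CC)CC(C)(C)O[Si](CC)(CC)CC)ccc(Oc2c(OCOCC[Si](C)(C)C)cc(C)cc2CO[Si](C)(C)C(C)(C)C)c1C=O | intermediate
30 | 6-(ArB-oxy)-2-methoxy-3-[(S)-3-methyl-1,3-bis(TES-oxy)butyl]benzoic acid | COc1c([C@@H](O[Si](CC)(CC)CC)CC(C)(C)O[Si](CC)(CC)CC)ccc(Oc2c(OCOCC[Si](C)(C)C)cc(C)cc2CO[Si](C)(C)C(C)(C)C)c1C(=O)O | intermediate
31 | 3-[(S)-1,3-dihydroxy-3-methylbutyl]-6-[2-hydroxy-6-(hydroxymethyl)-4-methylphenoxy]-2-methoxybenzoic acid | COc1c([C@@H](O)CC(C)(C)O)ccc(Oc2c(O)cc(C)cc2CO)c1C(=O)O | target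

**Count and risks**

Total step count: 19 (steps 1–5 for 8, steps 6–13 for 21, step 14, steps 15–19).
Longest linear sequence: 14 steps (creosol 9 to target 31, steps 6–19).

Steps most likely to fail:

1. Step 14. The vinylketene may be lost to dimerisation, or the ynol ether and the phenol may be degraded under irradiation, before the cycloaddition and the ring closure are complete. The fallback generates the same ketene in the dark and sets out from 8. Wolff rearrangement in wet solvent (PhCO2Ag cat., Et3N, THF/H2O) should give (S,E)-7-methyl-5,7-bis(triethylsilyloxy)oct-3-enoic acid F1. 1-Chloro-N,N,2-trimethylprop-1-en-1-amine in CH2Cl2 should convert it under neutral conditions into (S,E)-7-methyl-5,7-bis(triethylsilyloxy)oct-3-enoyl chloride F2. Slow addition of F2 to 21 and Et3N in toluene should release vinylketene 22 by dehydrochlorination at a low stationary concentration, and [2+2] addition gives 23. Heating to 80–110 °C should then carry 23 through 24 and 25 to phenol 26, where the route is rejoined.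

2. Step 12. Ortho-lithiation of ring B or decomposition of the lithium aryloxyacetylide may compete with the elimination and exchange sequence, and capture by polymeric formaldehyde may be inefficient. The fallback avoids organolithium chemistry, sets out from phenol 14 and bypasses steps 11–13. Commercial 2-[(4-methoxybenzyl)oxy]acetaldehyde is converted by Corey–Fuchs dibromoolefination (CBr4, PPh3) into 1-{[(3,3-dibromoprop-2-en-1-yl)oxy]methyl}-4-methoxybenzene F3. Copper-catalysed C–O coupling of 14 with F3 (CuI, 2,2'-bipyridine, K3PO4, toluene, 110 °C) should replace the bromine trans to the chain and give ArB (Z)-1-bromo-3-(PMB-oxy)prop-1-enyl ether F4. Anti-elimination of HBr with KOt-Bu in THF should then give ynol ether 21, where the route is rejoined.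

3. Step 16. DDQ may abstract hydride at the C3 benzylic carbinol carbon of the very electron-rich ring A, with loss of the silyl ether and of the stereocentre, in competition with cleavage of the PMB ether. The fallback removes the oxidative deprotection and sets out from 20.
   - Silylation (Et3SiCl, imidazole, CH2Cl2) should give ArB 3-(triethylsilyloxy)prop-1-ynyl ether F5.
   - Under the conditions of step 14, F5 and 8 should pass through vinylketene 22, cyclobutenone F6, dienylketene F7 and cyclohexadienone F8 to the ring A phenol with a CH2OTES group on C1, F9.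
   - MeI/Cs2CO3 should give its methyl ether F10.
   - The chlorosulfonium conditions of step 3 should then convert the only primary triethylsilyl ether of F10 directly into aldehyde 29, where the route is rejoined one step shorter.

**Further compounds**

F1 | step 14 | (S,E)-7-methyl-5,7-bis(triethylsilyloxy)oct-3-enoic acid | OC(=O)C/C=C/[C@@H](O[Si](CC)(CC)CC)CC(C)(C)O[Si](CC)(CC)CC
F2 | step 14 | (S,E)-7-methyl-5,7-bis(triethylsilyloxy)oct-3-enoyl chloride | ClC(=O)C/C=C/[C@@H](O[Si](CC)(CC)CC)CC(C)(C)O[Si](CC)(CC)CC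
F3 | step 12 | 1-{[(3,3-dibromoprop-2-en-1-yl)oxy]methyl}-4-methoxybenzene | COc1ccc(COCC=C(Br)Br)cc1
F4 | step 12 | ArB (Z)-1-bromo-3-(4-methoxybenzyloxy)prop-1-enyl ether | COc1ccc(COC/C=C(/Oc2c(OCOCC[Si](C)(C)C)cc(C)cc2CO[Si](C)(C)C(C)(C)C)Br)cc1
F5 | step 16 | ArB 3-(triethylsilyloxy)prop-1-ynyl ether | CC[Si](CC)(CC)OCC#COc1c(OCOCC[Si](C)(C)C)cc(C)cc1CO[Si](C)(C)C(C)(C)C
F6 | step 16 | 3-(ArB-oxy)-2-[(TES-oxy)methyl]-4-[(S,E)-5-methyl-3,5-bis(TES-oxy)hex-1-enyl]cyclobut-2-en-1-one | CC[Si](CC)(CC)OCC1=C(Oc2c(OCOCC[Si](C)(C)C)cc(C)cc2CO[Si](C)(C)C(C)(C)C)C(/C=C/[C@@H](O[Si](CC)(CC)CC)CC(C)(C)O[Si](CC)(CC)CC)C1=O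
F7 | step 16 | (3E,5E,7S)-3-(ArB-oxy)-9-methyl-2-[(TES-oxy)methyl]-7,9-bis(TES-oxy)deca-1,3,5-trien-1-one | CC[Si](CC)(CC)OCC(=C=O)/C(Oc1c(OCOCC[Si](C)(C)C)cc(C)cc1CO[Si](C)(C)C(C)(C)C)=C\C=C\[C@@H](O[Si](CC)(CC)CC)CC(C)(C)O[Si](CC)(CC)CC
F8 | step 16 | 3-(ArB-oxy)-2-[(TES-oxy)methyl]-6-[(S)-3-methyl-1,3-bis(TES-oxy)butyl]cyclohexa-2,4-dien-1-one | CC[Si](CC)(CC)OCC1=C(Oc2c(OCOCC[Si](C)(C)C)cc(C)cc2CO[Si](C)(C)C(C)(C)C)C=CC([C@@H](O[Si](CC)(CC)CC)CC(C)(C)O[Si](CC)(CC)CC)C1=O
F9 | step 16 | 3-(ArB-oxy)-2-[(TES-oxy)methyl]-6-[(S)-3-methyl-1,3-bis(TES-oxy)butyl]phenol | Oc1c([C@@H](O[Si](CC)(CC)CC)CC(C)(C)O[Si](CC)(CC)CC)ccc(Oc2c(OCOCC[Si](C)(C)C)cc(C)cc2CO[Si](C)(C)C(C)(C)C)c1CO[Si](CC)(CC)CC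
F10 | step 16 | 1-(ArB-oxy)-3-methoxy-2-[(TES-oxy)methyl]-4-[(S)-3-methyl-1,3-bis(TES-oxy)butyl]benzene | COc1c([C@@H](O[Si](CC)(CC)CC)CC(C)(C)O[Si](CC)(CC)CC)ccc(Oc2c(OCOCC[Si](C)(C)C)cc(C)cc2CO[Si](C)(C)C(C)(C)C)c1CO[Si](CC)(CC)CC
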